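**Plan**
1. The last cut is the vinylic O1–C5 bond of the furan-2(5H)-one. O1 sits on an sp2 carbon (C5) that is held cis to the carboxyl carbon C2 by the ring C3=C4 double bond, so a (2Z,4E)-4-iodo-2,4-dienoic acid can close the ring by copper-mediated C(sp2)–O coupling with retention. This gives the E-ylidene, which anti-addition 5-exo-dig lactonisation of an enynoic acid would not give.
2. Further cuts: C4–C5 (Sonogashira, iodoacrylate head plus chain alkyne), the sp2–sp3 bond and the C=C of the central trisubstituted alkene (B-alkyl Suzuki, iodo-Wittig), and the allylic C–C bond beside the furan-side alkene (Johnson–Claisen).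
3. Forward: 3-bromofuran is grown into the E-enal and the Z-vinyl iodide (steps 1–6) and joined to a chiral enyne from an Evans allylation (7–12). Desilylation, Sonogashira coupling, syn hydrostannation/iodination and saponification follow (13–17). The butenolide, the only ring built (the furan is bought), closes last (18).
4. Stereochemistry: the R centre comes from the oxazolidinone auxiliary, the E alkene from the chair Claisen, the Z alkene from the Z-iodide coupled with retention, the cis C2=C3 unit from the Z-selective iodo-aldol, and the E-ylidene from syn H–Sn addition followed by retentive Sn→I and I→O exchange.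

Key step: step 18

Assumption: the SMILES is read as written, i.e. side chain anti to the ring oxygen at the exocyclic double bond (5E), R at the methine carbon, Z at the central and E at the furan-side trisubstituted alkene.

**Route**

Step 1
Reactants: 1 3-bromofuran
Product: 3 3-(furan-3-yl)propan-1-ol, via furan-3-yllithium 2 (not isolated)
Conditions: n-BuLi, THF, −78 °C; oxetane, BF3·OEt2, −78 °C; then H2O
Reagents that add atoms: oxetane, C1COC1; n-butyllithium, [Li]CCCC (lithium carried only in 2)
Why: Bromine–lithium exchange at −78 °C gives the 3-lithiofuran without migration to C2, and BF3-promoted ring opening of oxetane by an organolithium is an established three-carbon homologation to the primary alcohol.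

Step 2
Reactants: 3 3-(furan-3-yl)propan-1-ol
Product: 4 3-(furan-3-yl)propanal
Conditions: Dess–Martin periodinane, pyridine, CH2Cl2, 0 °C to rt
Reagents that add atoms: none
Why: Dess–Martin oxidation of a primary alcohol stops at the aldehyde, and the pyridine buffer keeps the acid-sensitive furan intact.

Step 3
Reactants: 4 3-(furan-3-yl)propanal
Product: 5 5-(furan-3-yl)-2-methylpent-1-en-3-ol (racemic)
Conditions: CH2=C(CH3)MgBr, THF, −78 to 0 °C
Reagents that add atoms: isopropenylmagnesium bromide, C=C(C)[Mg]Br
Why: Grignard 1,2-addition to an unhindered aldehyde; the carbinol centre is made racemic on purpose because step 4 destroys it.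

Step 4
Reactants: 5 5-(furan-3-yl)-2-methylpent-1-en-3-ol
Product: 7 ethyl (4E)-7-(furan-3-yl)-4-methylhept-4-enoate, via mixed ketene acetal 6 (not isolated)
Conditions: CH3C(OEt)3, cat. propionic acid, 140 °C, ethanol distilled off
Reagents that add atoms: triethyl orthoacetate, CCOC(C)(OCC)OCC
Why: Johnson–Claisen orthoester rearrangement: acid-catalysed exchange and loss of ethanol give the ketene acetal, whose [3,3]-shift through a chair with the furylethyl group equatorial should give the E-trisubstituted alkene.

Step 5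
Reactants: 7 ethyl (4E)-7-(furan-3-yl)-4-methylhept-4-enoate
Product: 8 (4E)-7-(furan-3-yl)-4-methylhept-4-enal
Conditions: i-Bu2AlH, CH2Cl2, −78 °C; aq. potassium sodium tartrate
Reagents that add atoms: none
Why: Partial ester reduction with i-Bu2AlH at −78 °C stops at the aluminium hemiacetal, which releases the aldehyde on work-up; alkene and furan are inert.

Step 6
Reactants: 8 (4E)-7-(furan-3-yl)-4-methylhept-4-enal
Product: 9 3-[(3E,7Z)-8-iodo-4-methylnona-3,7-dien-1-yl]furan
Conditions: EtPPh3I, n-BuLi, THF, rt; I2, −78 °C; NaN(SiMe3)2, −20 °C; then 8, −78 to −20 °C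
Reagents that add atoms: (1-iodoethylidene)triphenylphosphorane, CC(I)=P(c1ccccc1)(c1ccccc1)c1ccccc1, made in the flask from ethyltriphenylphosphonium iodide, CC[P+](c1ccccc1)(c1ccccc1)c1ccccc1.[I-], and iodine, II
Why: Stork–Zhao-type Wittig olefination with the non-stabilised α-iodo ylide is kinetically Z-selective and should give the (Z)-2-iodoalk-2-ene needed for a stereoretentive coupling.

Step 7
Reactants: 10 (4S)-4-benzyl-3-propanoyl-1,3-oxazolidin-2-one
Product: 12 (4S)-4-benzyl-3-[(2R)-2-methylpent-4-enoyl]-1,3-oxazolidin-2-one, via sodium Z-enolate 11 (not isolated)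
Conditions: NaN(SiMe3)2, THF, −78 °C; allyl iodide, −78 to −45 °C
Reagents that add atoms: allyl iodide, C=CCI; sodium bis(trimethylsilyl)amide, [Na+].C[Si](C)(C)[N-][Si](C)(C)C (sodium carried only in 11)
Why: Evans asymmetric alkylation: the chelated sodium Z-enolate is allylated on the face opposite the benzyl group, which sets the new centre as R.

Step 8
Reactants: 12 (4S)-4-benzyl-3-[(2R)-2-methylpent-4-enoyl]-1,3-oxazolidin-2-one
Product: 13 (2R)-2-methylpent-4-en-1-ol
Conditions: LiBH4, H2O (1 equiv), Et2O, 0 °C
Reagents that add atoms: none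
Why: Reductive cleavage of the imide with LiBH4 releases the primary alcohol and the recoverable auxiliary without touching the α-stereocentre or the alkene.

Step 9
Reactants: 13 (2R)-2-methylpent-4-en-1-ol
Product: 14 (2R)-2-methylpent-4-enal
Conditions: Dess–Martin periodinane, pyridine, CH2Cl2, 0 °C; used at once as a cold solution
Reagents that add atoms: none
Why: Buffered Dess–Martin oxidation gives the α-branched aldehyde under non-epimerising conditions, and immediate use avoids loss of the volatile, configurationally labile product.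

Step 10
Reactants: 14 (2R)-2-methylpent-4-enal
Product: 15 (3R)-1,1-dibromo-3-methylhexa-1,5-diene
Conditions: CBr4, PPh3, CH2Cl2, 0 °C
Reagents that add atoms: carbon tetrabromide, BrC(Br)(Br)Br
Why: Ramirez dibromo-olefination (first stage of the Corey–Fuchs sequence) runs under essentially neutral conditions, so the α-centre is kept.

Step 11
Reactants: 15 (3R)-1,1-dibromo-3-methylhexa-1,5-diene
Product: 17 triisopropyl[(3R)-3-methylhex-5-en-1-yn-1-yl]silane, via lithium acetylide 16 (not isolated)
Conditions: n-BuLi (2.1 equiv), THF, −78 to 0 °C; i-Pr3SiOTf, −78 °C to rt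
Reagents that add atoms: triisopropylsilyl trifluoromethanesulfonate, CC(C)[Si](C(C)C)(C(C)C)OS(=O)(=O)C(F)(F)F; n-butyllithium, [Li]CCCC (lithium carried only in 16)
Why: Second stage of the Corey–Fuchs sequence: bromine–lithium exchange and Fritsch–Buttenberg–Wiechell rearrangement give the lithium acetylide, which is capped with the bulky silyl group; the propargylic centre is not acidic enough to epimerise.

Step 12
Reactants: 17 triisopropyl[(3R)-3-methylhex-5-en-1-yn-1-yl]silane; 9 3-[(3E,7Z)-8-iodo-4-methylnona-3,7-dien-1-yl]furan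
Product: 19 triisopropyl[(3R,7Z,11E)-14-(furan-3-yl)-3,7,11-trimethyltetradeca-7,11-dien-1-yn-1-yl]silane, via B-alkyl-9-BBN adduct 18 (not isolated)
Conditions: 9-BBN, THF, 0 °C to rt; then 9, Pd(dppf)Cl2, AsPh3, Cs2CO3, DMF/H2O, rt
Reagents that add atoms: 9-borabicyclo[3.3.1]nonane, [H]B1C2CCCC1CCC2 (boron carried only in 18)
Why: 9-BBN hydroborates the terminal alkene in preference to the shielded silyl alkyne, and the B-alkyl Suzuki–Miyaura coupling with the vinyl iodide proceeds with retention, which fixes the Z geometry of the central trisubstituted alkene.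

Step 13
Reactants: 19 triisopropyl[(3R,7Z,11E)-14-(furan-3-yl)-3,7,11-trimethyltetradeca-7,11-dien-1-yn-1-yl]silane
Product: 20 3-[(3E,7Z,12R)-4,8,12-trimethyltetradeca-3,7-dien-13-yn-1-yl]furan
Conditions: Bu4NF, THF, 0 °C to rt
Reagents that add atoms: none
Why: Fluoride-induced protodesilylation of the alkynylsilane; nothing else in the molecule is fluoride-labile.

Step 14
Reactants: 21 methyl propiolate
Product: 23 methyl (2Z)-2-(hydroxymethyl)-3-iodoprop-2-enoate, via aluminium iodoallenolate 22 (not isolated)
Conditions: Et2AlI, CH2Cl2, 0 °C; CH2O gas (from cracked paraformaldehyde), −78 to 0 °C; aq. potassium sodium tartrate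
Reagents that add atoms: diethylaluminium iodide, CC[Al](I)CC; formaldehyde, C=O
Why: Iodo-aldol (β-iodo Baylis–Hillman-type) reaction: conjugate addition of iodide gives the aluminium iodoallenolate, which is hydroxymethylated at the α-carbon anti to iodine, so the iodine ends cis to the ester (Z).

Step 15
Reactants: 20 3-[(3E,7Z,12R)-4,8,12-trimethyltetradeca-3,7-dien-13-yn-1-yl]furan; 23 methyl (2Z)-2-(hydroxymethyl)-3-iodoprop-2-enoate
Product: 24 methyl (2Z,6R,10Z,14E)-17-(furan-3-yl)-2-(hydroxymethyl)-6,10,14-trimethylheptadeca-2,10,14-trien-4-ynoate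
Conditions: Pd(PPh3)2Cl2 (3 mol %), CuI (6 mol %), Et3N, THF, rt, degassed
Reagents that add atoms: none
Why: Sonogashira coupling of the electron-poor vinyl iodide occurs with retention, placing the alkyne cis to the ester; the carboxyl is kept as its methyl ester so that no anti-oxymetalation to the Z-butenolide can occur.

Step 16
Reactants: 24 methyl (2Z,6R,10Z,14E)-17-(furan-3-yl)-2-(hydroxymethyl)-6,10,14-trimethylheptadeca-2,10,14-trien-4-ynoate
Product: 26 methyl (2Z,4E,6R,10Z,14E)-17-(furan-3-yl)-2-(hydroxymethyl)-4-iodo-6,10,14-trimethylheptadeca-2,4,10,14-tetraenoate, via C4 vinylstannane 25 (not isolated)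
Conditions: Bu3SnH (slow addition), Pd(PPh3)2Cl2 (3 mol %), THF, 0 °C; then I2, CH2Cl2, −78 to 0 °C
Reagents that add atoms: tributyltin hydride, CCCC[SnH](CCCC)CCCC (tin carried only in 25); iodine, II
Why: Palladium-catalysed hydrostannation is a syn addition that should place hydrogen on the electrophilic, branched δ-carbon and tin on C4 next to the Z-enoate (electronic and steric bias of a Z-2-en-4-ynoate), and iododestannylation occurs with retention, giving the (4E)-iodide.

Step 17
Reactants: 26 methyl (2Z,4E,6R,10Z,14E)-17-(furan-3-yl)-2-(hydroxymethyl)-4-iodo-6,10,14-trimethylheptadeca-2,4,10,14-tetraenoate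
Product: 27 (2Z,4E,6R,10Z,14E)-17-(furan-3-yl)-2-(hydroxymethyl)-4-iodo-6,10,14-trimethylheptadeca-2,4,10,14-tetraenoic acid
Conditions: LiOH, THF/MeOH/H2O, rt; then 0.5 M HCl to pH 4, 0 °C
Reagents that add atoms: lithium hydroxide, [Li+].[OH-] (its oxygen becomes the acid OH)
Why: Saponification of the methyl ester; the vinyl iodide has no anti-periplanar hydrogen for elimination (H and I are cis) and the mildly acidic work-up spares the furan.

Step 18
Reactants: 27 (2Z,4E,6R,10Z,14E)-17-(furan-3-yl)-2-(hydroxymethyl)-4-iodo-6,10,14-trimethylheptadeca-2,4,10,14-tetraenoic acid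
Product: 28 (5E)-5-[(2R,6Z,10E)-13-(furan-3-yl)-2,6,10-trimethyltrideca-6,10-dien-1-ylidene]-3-(hydroxymethyl)furan-2(5H)-one
Conditions: CuI (10 mol %), trans-N,N'-dimethylcyclohexane-1,2-diamine (20 mol %), Cs2CO3, THF, 50 °C, dark, argon
Reagents that add atoms: none
Why: The caesium carboxylate binds diamine-ligated monovalent copper, which inserts into the neighbouring C4–I bond to give a six-membered trivalent copper metallacycle and then forms the C–O bond by reductive elimination with retention at the vinylic carbon. The closest known reaction type is the CuI-catalysed intramolecular O-vinylation of carboxylic acids with vinyl halides (Ullmann-type C–O coupling to enol lactones), together with the stereoretentive formation of enol esters from vinyl halides and copper carboxylates. The furan-2(5H)-one ring closes in a 5-exo sense by substitution at the sp2 carbon, the ylidene double bond staying outside the new ring. No new stereocentre arises: the E geometry of the exocyclic double bond is dictated by the (4E)-iodide made by syn H–Sn addition, and the remote R centre is not involved. The step needs retention over E-to-Z drift, ring closure over intermolecular O-vinylation by the free primary alcohol, and no vinylogous enolisation at the allylic methine. The cis C2=C3 bond holds the carboxylate at bonding distance from C4 while the hydroxymethyl group is held trans and cannot reach it, and the carbonate base, moderate temperature and exclusion of light protect the less stable E-ylidene.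

**Compound list**
1 | 3-bromofuran | Brc1ccoc1 | starting material
2 | furan-3-yllithium (formed in the flask) | [Li]c1ccoc1 | intermediate
3 | 3-(furan-3-yl)propan-1-ol | OCCCc1ccoc1 | intermediate
4 | 3-(furan-3-yl)propanal | O=CCCc1ccoc1 | intermediate
5 | 5-(furan-3-yl)-2-methylpent-1-en-3-ol (racemic) | C=C(C)C(O)CCc1ccoc1 | intermediate
6 | 3-{3-[(1-ethoxyethenyl)oxy]-4-methylpent-4-en-1-yl}furan (mixed ketene acetal, formed in the flask) | C=C(OCC)OC(CCc1ccoc1)C(C)=C | intermediate
7 | ethyl (4E)-7-(furan-3-yl)-4-methylhept-4-enoate | CCOC(=O)CC/C(C)=C/CCc1ccoc1 | intermediate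
8 | (4E)-7-(furan-3-yl)-4-methylhept-4-enal | O=CCC/C(C)=C/CCc1ccoc1 | intermediate
9 | 3-[(3E,7Z)-8-iodo-4-methylnona-3,7-dien-1-yl]furan | C/C(I)=C/CC/C(C)=C/CCc1ccoc1 | intermediate
10 | (4S)-4-benzyl-3-propanoyl-1,3-oxazolidin-2-one | CCC(=O)N1[C@@H](Cc2ccccc2)COC1=O | starting material
11 | sodium (Z)-enolate of 10 (formed in the flask) | C/C=C(\[O-])N1[C@@H](Cc2ccccc2)COC1=O.[Na+] | intermediate
12 | (4S)-4-benzyl-3-[(2R)-2-methylpent-4-enoyl]-1,3-oxazolidin-2-one | C=CC[C@@H](C)C(=O)N1[C@@H](Cc2ccccc2)COC1=O | intermediate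
13 | (2R)-2-methylpent-4-en-1-ol | C=CC[C@@H](C)CO | intermediate
14 | (2R)-2-methylpent-4-enal | C=CC[C@@H](C)C=O | intermediate
15 | (3R)-1,1-dibromo-3-methylhexa-1,5-diene | C=CC[C@@H](C)C=C(Br)Br | intermediate
16 | [(3R)-3-methylhex-5-en-1-yn-1-yl]lithium (formed in the flask) | C=CC[C@@H](C)C#C[Li] | intermediate
17 | triisopropyl[(3R)-3-methylhex-5-en-1-yn-1-yl]silane | C=CC[C@@H](C)C#C[Si](C(C)C)(C(C)C)C(C)C | intermediate
18 | 9-[(4R)-4-methyl-6-(triisopropylsilyl)hex-5-yn-1-yl]-9-borabicyclo[3.3.1]nonane (formed in the flask) | B1(CCC[C@@H](C)C#C[Si](C(C)C)(C(C)C)C(C)C)C2CCCC1CCC2 | intermediate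
19 | triisopropyl[(3R,7Z,11E)-14-(furan-3-yl)-3,7,11-trimethyltetradeca-7,11-dien-1-yn-1-yl]silane | C/C(=C/CC/C(C)=C/CCc1ccoc1)CCC[C@@H](C)C#C[Si](C(C)C)(C(C)C)C(C)C | intermediate
20 | 3-[(3E,7Z,12R)-4,8,12-trimethyltetradeca-3,7-dien-13-yn-1-yl]furan | C/C(=C/CC/C(C)=C/CCc1ccoc1)CCC[C@@H](C)C#C | intermediate
21 | methyl propiolate | C#CC(=O)OC | starting material
22 | diethylaluminium 3-iodo-1-methoxypropa-1,2-dien-1-olate (formed in the flask) | COC(O[Al](CC)CC)=C=CI | intermediate
23 | methyl (2Z)-2-(hydroxymethyl)-3-iodoprop-2-enoate | COC(=O)/C(CO)=C\I | intermediate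
24 | methyl (2Z,6R,10Z,14E)-17-(furan-3-yl)-2-(hydroxymethyl)-6,10,14-trimethylheptadeca-2,10,14-trien-4-ynoate | C/C(=C/CC/C(C)=C/CCc1ccoc1)CCC[C@@H](C)C#C/C=C(/CO)C(=O)OC | intermediate
25 | methyl (2Z,4E,6R,10Z,14E)-17-(furan-3-yl)-2-(hydroxymethyl)-6,10,14-trimethyl-4-(tributylstannyl)heptadeca-2,4,10,14-tetraenoate (formed in the flask) | C/C(=C/CC/C(C)=C/CCc1ccoc1)CCC[C@@H](C)/C=C(\C=C(/C(=O)OC)CO)[Sn](CCCC)(CCCC)CCCC | intermediate
26 | methyl (2Z,4E,6R,10Z,14E)-17-(furan-3-yl)-2-(hydroxymethyl)-4-iodo-6,10,14-trimethylheptadeca-2,4,10,14-tetraenoate | C/C(=C/CC/C(C)=C/CCc1ccoc1)CCC[C@@H](C)/C=C(I)\C=C(/C(=O)OC)CO | intermediate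
27 | (2Z,4E,6R,10Z,14E)-17-(furan-3-yl)-2-(hydroxymethyl)-4-iodo-6,10,14-trimethylheptadeca-2,4,10,14-tetraenoic acid | C/C(=C/CC/C(C)=C/CCc1ccoc1)CCC[C@@H](C)/C=C(I)\C=C(/C(=O)O)CO | intermediate
28 | (5E)-5-[(2R,6Z,10E)-13-(furan-3-yl)-2,6,10-trimethyltrideca-6,10-dien-1-ylidene]-3-(hydroxymethyl)furan-2(5H)-one | C/C(=C/CC/C(C)=C/CCc1ccoc1)CCC[C@@H](C)/C=C1\C=C(CO)C(=O)O1 | target

**Step count and risks**
Total steps: 18. Longest linear sequence: 12 steps (steps 1–6, 12, 13, 15–18).

Steps most likely to fail:

- Step 18. The exocyclic double bond may drift from E to the more stable Z geometry under heat, base or iodide, the vinyl iodide may be reduced instead of coupled, or turnover at the hindered vinylic carbon may be slow. The fallback sets out from iodo ester 26 and comes back at target 28. Miyaura borylation of 26 (B2pin2, Pd(dppf)Cl2, KOAc, dioxane, 60 °C), which keeps the alkene geometry, should give the alkenyl pinacolboronate ester F1. Saponification with LiOH should give the boronate acid F2. An oxidative Chan–Lam-type acyloxylation (Cu(OAc)2, pyridine, molecular sieves, air, CH2Cl2, rt) then closes the same C–O bond with retention from a nucleophilic vinyl carbon under unheated, nearly neutral conditions, giving 28.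

- Step 16. Tin may be delivered to the distal alkyne carbon, the enoate may be reduced, or iodine may attack the furan or the trisubstituted alkenes during the tin–iodine exchange. The fallback sets out from enynoate 24 and comes back at target 28 without tin or a vinyl iodide. Saponification of 24 (LiOH) should give the enynoic acid F3. AgNO3-catalysed anti 5-exo-dig lactonisation in acetone should give the (5Z)-ylidene butenolide F4. Irradiation at 350 nm in benzene should set up a Z/E mixture, from which 28 is separated by chromatography and F4 is recycled.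

- Step 6. The α-iodo ylide may decompose or scramble iodine before it meets the aldehyde, lowering conversion and Z selectivity. The fallback sets out from aldehyde 8 and comes back at silyl alkyne 19. Ramirez dibromo-olefination of 8 (CBr4, PPh3) should give the 1,1-dibromoalkene F5. A trans-selective Negishi monomethylation (MeZnCl, Pd(DPEphos)Cl2, THF) replaces only the bromine trans to the chain and should give the (Z)-2-bromoalkene F6. B-alkyl Suzuki coupling of F6 with borane 18 (Pd(t-Bu3P)2, Cs2CO3, THF/H2O), which proceeds with retention, should give 19.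

**Further compounds**
F1 | step 18 | methyl (2Z,4Z,6R,10Z,14E)-17-(furan-3-yl)-2-(hydroxymethyl)-6,10,14-trimethyl-4-(4,4,5,5-tetramethyl-1,3,2-dioxaborolan-2-yl)heptadeca-2,4,10,14-tetraenoate | C/C(=C/CC/C(C)=C/CCc1ccoc1)CCC[C@@H](C)/C=C(\C=C(/C(=O)OC)CO)B1OC(C)(C)C(C)(C)O1
F2 | step 18 | (2Z,4Z,6R,10Z,14E)-17-(furan-3-yl)-2-(hydroxymethyl)-6,10,14-trimethyl-4-(4,4,5,5-tetramethyl-1,3,2-dioxaborolan-2-yl)heptadeca-2,4,10,14-tetraenoic acid | C/C(=C/CC/C(C)=C/CCc1ccoc1)CCC[C@@H](C)/C=C(\C=C(/C(=O)O)CO)B1OC(C)(C)C(C)(C)O1
F3 | step 16 | (2Z,6R,10Z,14E)-17-(furan-3-yl)-2-(hydroxymethyl)-6,10,14-trimethylheptadeca-2,10,14-trien-4-ynoic acid | C/C(=C/CC/C(C)=C/CCc1ccoc1)CCC[C@@H](C)C#C/C=C(/CO)C(=O)O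
F4 | step 16 | (5Z)-5-[(2R,6Z,10E)-13-(furan-3-yl)-2,6,10-trimethyltrideca-6,10-dien-1-ylidene]-3-(hydroxymethyl)furan-2(5H)-one | C/C(=C/CC/C(C)=C/CCc1ccoc1)CCC[C@@H](C)/C=C1/C=C(CO)C(=O)O1
F5 | step 6 | 3-[(3E)-8,8-dibromo-4-methylocta-3,7-dien-1-yl]furan | BrC(Br)=CCC/C(C)=C/CCc1ccoc1
F6 | step 6 | 3-[(3E,7Z)-8-bromo-4-methylnona-3,7-dien-1-yl]furan | C/C(Br)=C/CC/C(C)=C/CCc1ccoc1
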